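**Plan**

- Labdane numbering is used throughout: decalin C1–C10, gem-dimethyl on C4, methyl on C10, C17 on C8, chain C11–C16 on C9.
- Cuts: the dioxepine at O–C15 (hemiperoxyacetal) and O–C11 (hydroperoxide from an allylic alcohol); the chain at C13–C14 and C11–C12; C17 and C11 off ring B, back to a trans-fused Δ7-9-ketone; ring A at C2=C3, C1–C10 and C4–C5.
- Forward: ring B is (R)-carvone. C4 (carrying C3 as an aldehyde) is added to C5, then a vinylphosphonium salt brings C1–C2 to C10 and the ylide at C2 closes ring A onto C3. C11, C17 and the C7 oxygen follow, then the C12–C16 chain, and the peroxide ring closes last.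
- What makes the ring closure possible: C2 and C3 are bare methylenes between the quaternary carbons C4 and C10 of ring A. C3 can therefore be a non-enolisable aldehyde on C4, and C2 an ylide carbon two atoms from the C9-enolate carbon C10, with both arms trans-diequatorial on ring B.
- Stereochemistry: the carvone centre (C7, as acetate) sets C5, C5 sets C10, the C10 methyl sets C9, the ring B chair sets C7. C11 comes from face-selective capture of an allyl cation (both alcohol epimers converge) and C15 from equilibration.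

Key step: step 3

Remark: C15 is a hemiperoxyacetal carbon that epimerises through the open hydroperoxy aldehyde; the configuration of the target is assumed to be the thermodynamically preferred one.

**Route**

Step 1
Reactants: 1 (R)-(−)-carvone
Product: 4 (R)-4-methyl-5-oxocyclohex-3-en-1-yl acetate, via methoxy hydroperoxide 2 (not isolated), via peracetate 3 (not isolated)
Conditions: O3, CH2Cl2/MeOH, −78 °C (dye end point); then Ac2O, Et3N, DMAP (cat.), 0 °C → rt
Reagents that add atoms: ozone, [O-][O+]=O; methanol, CO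
Why: Ozone cleaves only the electron-rich isopropenyl alkene, methanol traps the carbonyl oxide, and O-acetylation triggers the Criegee rearrangement, in which the ring carbon migrates to oxygen with retention (acetate then removes the O-methyl group as methyl acetate), so the carvone stereocentre becomes the C7 acetate unchanged.

Step 2
Reactants: 4 (R)-4-methyl-5-oxocyclohex-3-en-1-yl acetate; 5 2-methyl-1-(trimethylsilyloxy)prop-1-ene
Product: 6 trans-4-methyl-5-(2-methyl-1-oxopropan-2-yl)-3-(trimethylsilyloxy)cyclohex-3-en-1-yl acetate (C7 acetoxy α, C5 aldehyde arm β)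
Conditions: Tf2NH (2 mol %), CH2Cl2, −78 °C; Et3N quench, non-aqueous work-up
Reagents that add atoms: none
Why: Mukaiyama–Michael addition catalysed by the silyl triflimide formed in situ: the enol silane should add to the enone β-carbon (C5) by axial attack anti to the acetoxy group, giving the 3,5-trans product and the quaternary C4, and silyl transfer leaves the C9–C10 enol ether regiodefined beside a free, non-enolisable C3 aldehyde.

Step 3
Reactants: 6 silyl enol ether aldehyde; 7 vinyltriphenylphosphonium bromide
Product: 10 7α-acetoxy-4,4,10β-trimethyl-5α-decal-2-en-9-one (trans-fused; ring A alkene C2=C3), via ammonium enolate 8 (not isolated), via phosphorus ylide 9 (not isolated)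
Conditions: Bu4N[Ph3SiF2] (1.1 equiv, added slowly to 6 and 7), MeCN/CH2Cl2, −40 °C → rt
Reagents that add atoms: none
Why: Fluoride removes the trimethylsilyl group and frees the C9–C10 enolate 8 regiospecifically; C10 adds to the terminal carbon of the vinylphosphonium salt (which becomes C1), the resulting ylide 9 at C2 attacks the C3 aldehyde, and the oxaphosphetane collapses to the C2=C3 alkene and Ph3P=O. The closest known reaction type is the tandem conjugate addition–intramolecular Wittig annulation of carbonyl-bearing enolates with vinyltriphenylphosphonium salts, including enolates formed by conjugate addition to cyclohexenones. Ring A closes as a six-membered ring by 6-exo-trig attack of the ylide carbon C2 on the C3 carbonyl, from arms that sit trans-diequatorial on the chair of ring B. The only new stereocentre, quaternary C10, is controlled by C5: A(1,2) strain with the C10 methyl holds the CMe2CHO group pseudoaxial on the β face, so the acceptor should add to the α face and C1 ends trans to C4, which is the trans ring fusion. The step needs reaction at C10 and not C8, C- and not O-alkylation, and conjugate addition before any aldol reaction; the silyl enol ether fixes the site, the soft unhindered acceptor favours C–C bond formation, and the C3 aldehyde is non-enolisable and could reach C10 only through a four-membered ring.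

Step 4
Reactants: 10 7α-acetoxy-4,4,10β-trimethyl-5α-decal-2-en-9-one
Product: 11 7α-acetoxy-4,4,10β-trimethyl-5α-decalin-9-one
Conditions: H2 (1 atm), 10% Pd/C, EtOAc, rt
Reagents that add atoms: none
Why: Heterogeneous hydrogenation of the only C=C bond; no stereocentre is formed.

Step 5
Reactants: 11 7α-acetoxy-4,4,10β-trimethyl-5α-decalin-9-one
Product: 12 (4aS,8aS)-5,5,8a-trimethyl-4a,5,6,7,8,8a-hexahydronaphthalen-1(4H)-one (the Δ7-9-ketone)
Conditions: DBU, CH2Cl2, rt
Reagents that add atoms: none
Why: E1cB elimination of the β-acetoxy ketone (axial C7 acetate, only the C8 enolate can form because C10 is quaternary) gives the conjugated enone; the carvone centre has done its work and is removed.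

Step 6
Reactants: 13 4-methoxybenzyl alcohol; 14 tributyl(iodomethyl)stannane
Product: 15 tributyl[(4-methoxybenzyloxy)methyl]stannane
Conditions: NaH, THF/DMF, 0 °C → rt
Reagents that add atoms: none
Why: Williamson ether synthesis by SN2 attack of the sodium alkoxide on the primary iodide.

Step 7
Reactants: 12 Δ7-9-ketone; 15 tributyl[(4-methoxybenzyloxy)methyl]stannane
Product: 17 9-hydroxy-9-[(4-methoxybenzyloxy)methyl]-4,4,10β-trimethyl-5α-decal-7-ene (9β-OH drawn), via alkoxymethyllithium 16 (not isolated)
Conditions: 15, n-BuLi, THF, −78 °C; then 12, −78 °C; H2O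
Reagents that add atoms: none
Why: Tin–lithium exchange gives a hard α-alkoxymethyllithium that adds 1,2 to the hindered enone carbonyl; the C9 configuration formed here is erased in step 8.

Step 8
Reactants: 17 tertiary allylic alcohol
Product: 18 9-[(4-methoxybenzyloxy)methyl]-4,4,10β-trimethyl-5α-decal-8-en-7-one
Conditions: [C5H5NH][CrO3Cl] (pyridinium chlorochromate), 4 Å molecular sieves, CH2Cl2, rt
Reagents that add atoms: none
Why: Babler–Dauben oxidative transposition: the chromate ester of the tertiary allylic alcohol shifts [3,3] to C7 and is oxidised, which moves the oxygen to C7 and places C11 on the β-carbon C9 of the new enone.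

Step 9
Reactants: 18 Δ8-7-ketone
Product: 20 8-(dimethylaminomethyl)-9β-[(4-methoxybenzyloxy)methyl]-4,4,10β-trimethyl-5α,9α-decalin-7-one (C8 epimers), via silyl enol ether 19 (not isolated)
Conditions: Cu(OAc)2·H2O (5 mol %), 1,2-bis(diphenylphosphino)benzene (5 mol %), PhMe2SiH, toluene, rt; then [Me2N=CH2]I, CH2Cl2, rt; aq. NaHCO3
Reagents that add atoms: N,N-dimethylmethyleneiminium iodide, C=[N+](C)C.[I-]
Why: Copper hydride conjugate reduction should deliver hydride to C9 from the α face, opposite the axial C10 methyl (9α-H, C11 β-equatorial), and the regiodefined silyl enol ether is then aminomethylated at C8 in a Mannich reaction.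

Step 10
Reactants: 20 Mannich base
Product: 22 9β-[(4-methoxybenzyloxy)methyl]-8-methylene-4,4,10β-trimethyl-5α,9α-decalin-7-one, via methiodide 21 (not isolated)
Conditions: MeI, Et2O/CH2Cl2, rt; then aq. NaHCO3, CH2Cl2, rt
Reagents that add atoms: none
Why: Quaternisation followed by mild-base E1cB (Hofmann-type) loss of trimethylamine gives the exocyclic enone (C8=C17) without base strong enough to move the alkene into the ring.

Step 11
Reactants: 22 8-methylene-7-ketone
Product: 23 7β-hydroxy-9β-[(4-methoxybenzyloxy)methyl]-8-methylene-4,4,10β-trimethyl-5α,9α-decalin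
Conditions: NaBH4, CeCl3·7H2O, MeOH, −78 °C
Reagents that add atoms: none
Why: Luche 1,2-reduction; hydride should add axially from the α face of the ring B chair, giving the equatorial 7β-alcohol.

Step 12
Reactants: 23 7β-allylic alcohol
Product: 24 7β-(tert-butyldimethylsilyloxy)-9β-[(4-methoxybenzyloxy)methyl]-8-methylene-4,4,10β-trimethyl-5α,9α-decalin
Conditions: TBSOTf, 2,6-lutidine, CH2Cl2, −78 → 0 °C
Reagents that add atoms: tert-butyldimethylsilyl trifluoromethanesulfonate, CC(C)(C)[Si](C)(C)OS(=O)(=O)C(F)(F)F
Why: Standard silylation of a hindered secondary alcohol with the silyl triflate.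

Step 13
Reactants: 24 silyl ether
Product: 25 7β-(tert-butyldimethylsilyloxy)-9β-(hydroxymethyl)-8-methylene-4,4,10β-trimethyl-5α,9α-decalin
Conditions: DDQ, CH2Cl2/pH 7 buffer, 0 °C
Reagents that add atoms: none
Why: Oxidative cleavage of the 4-methoxybenzyl ether, which leaves the silyl ether and the exocyclic alkene untouched.

Step 14
Reactants: 25 C11 alcohol
Product: 26 7β-(tert-butyldimethylsilyloxy)-8-methylene-4,4,10β-trimethyl-5α,9α-decalin-9β-carbaldehyde (C11 aldehyde)
Conditions: Dess–Martin periodinane, NaHCO3, CH2Cl2, 0 °C; used at once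
Reagents that add atoms: none
Why: Buffered, non-basic Dess–Martin oxidation, chosen so that the β,γ-unsaturated aldehyde does not isomerise into conjugation.

Step 15
Reactants: 26 C11 aldehyde; 27 3,3-diethoxyprop-1-yne
Product: 29 C11 propargylic alcohol carrying C12≡C13–CH(OEt)2 (epimer with oxygen on the face it has in the target drawn), via lithium acetylide 28 (not isolated)
Conditions: 27, n-BuLi, THF, −78 °C; then 26, −78 °C; H2O
Reagents that add atoms: none
Why: Acetylide addition to the aldehyde; Felkin–Anh attack anti to C10 should favour the epimer drawn, and both C11 epimers are expected to converge in step 18.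

Step 16
Reactants: 29 propargylic alcohol
Product: 31 (Z)-C13-iodo allylic alcohol (iodine cis to C11, acetal carbon C16 trans), via vinylalanate 30 (not isolated)
Conditions: NaAlH2(OCH2CH2OMe)2, THF, 0 °C → rt; then I2, −78 °C; aq. Na2S2O3, aq. potassium sodium tartrate
Reagents that add atoms: iodine, II
Why: Alkoxide-directed trans-hydroalumination puts hydride on C12 and aluminium on C13 in a five-membered alanate, and iodinolysis with retention gives the (Z)-iodoalkene.

Step 17
Reactants: 31 (Z)-iodoalkene; 32 (1,3-dioxolan-2-ylmethyl)zinc bromide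
Product: 33 (E)-allylic alcohol with C13 bearing CH(OEt)2 (C16) and CH2–(1,3-dioxolan-2-yl) (C14–C15), C14 cis to C11
Conditions: Pd(PPh3)4 (5 mol %), 32 (excess), THF, 50 °C
Reagents that add atoms: none
Why: Negishi sp2–sp3 coupling with retention of alkene geometry, which places C14 cis to C11 as the seven-membered ring requires.

Step 18
Reactants: 33 bis-acetal allylic alcohol
Product: 36 7-O-tert-butyldimethylsilyl ether of the target, via hydroperoxy bis-acetal 34 (not isolated), via hydroperoxy dial 35 (not isolated)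
Conditions: H2O2 (anhydrous, in Et2O, excess), H2SO4 (cat.), −20 → 0 °C; then THF/H2O, rt; NaHCO3
Reagents that add atoms: hydrogen peroxide, OO; water, O
Why: Acid-catalysed perhydrolysis of the allylic alcohol by an SN1 path, in which both C11 epimers give one allyl cation that H2O2 should capture at C11 (C13 is fully substituted and deactivated by the acetal carbon) on the face anti to C10, giving the 11S hydroperoxide; aqueous acid then frees both aldehydes and the hydroperoxide adds to the C15 aldehyde to close the hemiperoxyacetal, C15 settling by equilibration.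

Step 19
Reactants: 36 silyl-protected target
Product: 37 CNP0269954.2, (11S,15R)-11,15-epidioxy-7β,15-dihydroxylabda-8(17),12-dien-16-al
Conditions: HF·pyridine, THF/pyridine, 0 °C
Reagents that add atoms: none
Why: Acidic fluoride desilylation, which the peroxide, the hemiperoxyacetal and the enal should tolerate.

**Compound list**

1 | (R)-(−)-carvone | CC1=CC[C@H](CC1=O)C(C)=C | starting material
2 | (5R)-5-(1-hydroperoxy-1-methoxyethyl)-2-methylcyclohex-2-en-1-one | CC1=CC[C@H](CC1=O)C(C)(OC)OO | intermediate (not isolated)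
3 | (5R)-5-(1-acetylperoxy-1-methoxyethyl)-2-methylcyclohex-2-en-1-one | CC1=CC[C@H](CC1=O)C(C)(OC)OOC(C)=O | intermediate (not isolated)
4 | (R)-4-methyl-5-oxocyclohex-3-en-1-yl acetate | CC1=CC[C@H](CC1=O)OC(C)=O | intermediate
5 | 2-methyl-1-(trimethylsilyloxy)prop-1-ene | CC(C)=CO[Si](C)(C)C | starting material
6 | trans-4-methyl-5-(2-methyl-1-oxopropan-2-yl)-3-(trimethylsilyloxy)cyclohex-3-en-1-yl acetate | CC1=C(O[Si](C)(C)C)C[C@H](OC(C)=O)C[C@H]1C(C)(C)C=O | intermediate
7 | vinyltriphenylphosphonium bromide | C=C[P+](c1ccccc1)(c1ccccc1)c1ccccc1.[Br-] | starting material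
8 | tetrabutylammonium C9–C10 enolate of the keto aldehyde | CC1=C([O-])C[C@H](OC(C)=O)C[C@H]1C(C)(C)C=O.CCCC[N+](CCCC)(CCCC)CCCC | intermediate (not isolated)
9 | C2 phosphorus ylide (Michael adduct at C10) | C[C@@]1(CC=P(c2ccccc2)(c2ccccc2)c2ccccc2)C(=O)C[C@H](OC(C)=O)C[C@H]1C(C)(C)C=O | intermediate (not isolated)
10 | 7α-acetoxy-4,4,10β-trimethyl-5α-decal-2-en-9-one | C[C@]12CC=CC(C)(C)[C@@H]1C[C@H](CC2=O)OC(C)=O | intermediate
11 | 7α-acetoxy-4,4,10β-trimethyl-5α-decalin-9-one | C[C@]12CCCC(C)(C)[C@@H]1C[C@H](CC2=O)OC(C)=O | intermediate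
12 | (4aS,8aS)-5,5,8a-trimethyl-4a,5,6,7,8,8a-hexahydronaphthalen-1(4H)-one | C[C@]12CCCC(C)(C)[C@@H]1CC=CC2=O | intermediate
13 | 4-methoxybenzyl alcohol | COc1ccc(CO)cc1 | starting material
14 | tributyl(iodomethyl)stannane | CCCC[Sn](CCCC)(CCCC)CI | starting material
15 | tributyl[(4-methoxybenzyloxy)methyl]stannane | CCCC[Sn](CCCC)(CCCC)COCc1ccc(OC)cc1 | intermediate
16 | [(4-methoxybenzyloxy)methyl]lithium | [Li]COCc1ccc(OC)cc1 | intermediate (not isolated)
17 | 9-hydroxy-9-[(4-methoxybenzyloxy)methyl]-4,4,10β-trimethyl-5α-decal-7-ene | C[C@]12CCCC(C)(C)[C@@H]1CC=C[C@@]2(O)COCc1ccc(OC)cc1 | intermediate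
18 | 9-[(4-methoxybenzyloxy)methyl]-4,4,10β-trimethyl-5α-decal-8-en-7-one | C[C@]12CCCC(C)(C)[C@@H]1CC(=O)C=C2COCc1ccc(OC)cc1 | intermediate
19 | C7 dimethylphenylsilyl enol ether (Δ7, 9α-H) | C[C@]12CCCC(C)(C)[C@@H]1CC(O[Si](C)(C)c1ccccc1)=C[C@@H]2COCc1ccc(OC)cc1 | intermediate (not isolated)
20 | 8-(dimethylaminomethyl)-9β-[(4-methoxybenzyloxy)methyl]-4,4,10β-trimethyl-5α,9α-decalin-7-one (C8 epimers) | C[C@]12CCCC(C)(C)[C@@H]1CC(=O)C(CN(C)C)[C@@H]2COCc1ccc(OC)cc1 | intermediate
21 | methiodide of 20 | C[C@]12CCCC(C)(C)[C@@H]1CC(=O)C(C[N+](C)(C)C)[C@@H]2COCc1ccc(OC)cc1.[I-] | intermediate (not isolated)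
22 | 9β-[(4-methoxybenzyloxy)methyl]-8-methylene-4,4,10β-trimethyl-5α,9α-decalin-7-one | C[C@]12CCCC(C)(C)[C@@H]1CC(=O)C(=C)[C@@H]2COCc1ccc(OC)cc1 | intermediate
23 | 7β-hydroxy analogue of 22 | C[C@]12CCCC(C)(C)[C@@H]1C[C@H](O)C(=C)[C@@H]2COCc1ccc(OC)cc1 | intermediate
24 | 7β-tert-butyldimethylsilyl ether of 23 | C[C@]12CCCC(C)(C)[C@@H]1C[C@H](O[Si](C)(C)C(C)(C)C)C(=C)[C@@H]2COCc1ccc(OC)cc1 | intermediate
25 | 7β-(tert-butyldimethylsilyloxy)-9β-(hydroxymethyl)-8-methylene-4,4,10β-trimethyl-5α,9α-decalin | C[C@]12CCCC(C)(C)[C@@H]1C[C@H](O[Si](C)(C)C(C)(C)C)C(=C)[C@@H]2CO | intermediate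
26 | corresponding C11 aldehyde | C[C@]12CCCC(C)(C)[C@@H]1C[C@H](O[Si](C)(C)C(C)(C)C)C(=C)[C@@H]2C=O | intermediate
27 | 3,3-diethoxyprop-1-yne | C#CC(OCC)OCC | starting material
28 | lithium 3,3-diethoxyprop-1-yn-1-ide | [Li]C#CC(OCC)OCC | intermediate (not isolated)
29 | C11 propargylic alcohol (major epimer drawn) | C[C@]12CCCC(C)(C)[C@@H]1C[C@H](O[Si](C)(C)C(C)(C)C)C(=C)[C@@H]2[C@@H](O)C#CC(OCC)OCC | intermediate
30 | cyclic sodium alkoxyvinylalanate (Al on C13) | C[C@]12CCCC(C)(C)[C@@H]1C[C@H](O[Si](C)(C)C(C)(C)C)C(=C)[C@@H]2[C@H]1O[Al-](OCCOC)(OCCOC)C(C(OCC)OCC)=C1.[Na+] | intermediate (not isolated)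
31 | (Z)-C13-iodo allylic alcohol | C[C@]12CCCC(C)(C)[C@@H]1C[C@H](O[Si](C)(C)C(C)(C)C)C(=C)[C@@H]2[C@@H](O)/C=C(\I)C(OCC)OCC | intermediate
32 | (1,3-dioxolan-2-ylmethyl)zinc bromide | Br[Zn]CC1OCCO1 | starting material
33 | (E)-bis-acetal allylic alcohol | C[C@]12CCCC(C)(C)[C@@H]1C[C@H](O[Si](C)(C)C(C)(C)C)C(=C)[C@@H]2[C@@H](O)/C=C(\CC1OCCO1)C(OCC)OCC | intermediate
34 | (11S)-hydroperoxy bis-acetal | C[C@]12CCCC(C)(C)[C@@H]1C[C@H](O[Si](C)(C)C(C)(C)C)C(=C)[C@@H]2[C@@H](OO)/C=C(\CC1OCCO1)C(OCC)OCC | intermediate (not isolated)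
35 | (11S)-hydroperoxy 15,16-dial | C[C@]12CCCC(C)(C)[C@@H]1C[C@H](O[Si](C)(C)C(C)(C)C)C(=C)[C@@H]2[C@@H](OO)/C=C(\CC=O)C=O | intermediate (not isolated)
36 | 7-O-tert-butyldimethylsilyl ether of the target | C=C1[C@H]([C@@H]2C=C(C=O)C[C@H](O)OO2)[C@@]2(C)CCCC(C)(C)[C@@H]2C[C@@H]1O[Si](C)(C)C(C)(C)C | intermediate
37 | CNP0269954.2, (11S,15R)-11,15-epidioxy-7β,15-dihydroxylabda-8(17),12-dien-16-al | C=C1[C@H]([C@@H]2C=C(C=O)C[C@H](O)OO2)[C@@]2(C)CCCC(C)(C)[C@@H]2C[C@@H]1O | target

**Step count and risks**

Total: 19 steps. Longest linear sequence: 18 steps (steps 1–5 and 7–19 from 1; step 6 makes reagent 15).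

Steps most likely to fail:

1. Step 18. Ionisation at C11 may be followed by capture on the wrong face or at the wrong allyl terminus (C13), by a 1,2-hydride shift from C9, or by proton loss to a diene. The C16 acetal may also hydrolyse before the C–O exchange, which would shut the ionisation down. A fallback with defined stereochemistry sets out from 33. Mitsunobu inversion (4-nitrobenzoic acid, PPh3, diisopropyl azodicarboxylate) should give the C11-inverted 4-nitrobenzoate F1. Methanolysis (K2CO3, MeOH) gives the C11-epimeric alcohol F2, and mesylation (MsCl, Et3N, −40 °C) the allylic methanesulfonate F3. SN2 displacement with H2O2/KOH in THF/MeOH at 0 °C (inversion; the acetals are inert to base and C13 is fully substituted) should give hydroperoxide 34, where the route is rejoined for the aqueous acid stage of step 18.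

2. Step 3. The free enolate may be protonated before it meets the acceptor (loss of C10 regiocontrol), the β-acetoxy ketone formed after the Michael addition may eliminate acetate, or addition at the congested C10 may be too slow. The fallback sets out from 6. Neutral Tsuji–Trost allylation of the silyl enol ether with allyl methyl carbonate (Pd2(dba)3, 1,2-bis(diphenylphosphino)ethane, THF) should give the C10-allyl keto aldehyde F4 with the same anti selectivity. Wittig methylenation of the aldehyde (Ph3P=CH2, THF, −78 → 0 °C; the α-quaternary ketone should not react) gives diene F5. Ring-closing metathesis with the second-generation Grubbs catalyst (CH2Cl2, 40 °C) then closes the same C2=C3 bond and returns to 10.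

3. Step 9. Hydride delivery to the congested β-carbon C9 may be slow, 1,2-reduction may compete, and the silyl enol ether may be hydrolysed before the Mannich reaction, which would lose the C8 regiochemistry. The fallback sets out from 18. Rhodium-catalysed 1,4-hydrosilylation (Et3SiH, RhCl(PPh3)3, benzene, 60 °C) should give the isolable triethylsilyl enol ether F6, with hydrogen again on the α face of C9. Mannich reaction of purified F6 with N,N-dimethylmethyleneiminium iodide returns to 20.

**Further compounds**

F1 | step 18 | C11-inverted 4-nitrobenzoate of 33 | C[C@]12CCCC(C)(C)[C@@H]1C[C@H](O[Si](C)(C)C(C)(C)C)C(=C)[C@@H]2[C@H](OC(=O)c1ccc(cc1)[N+](=O)[O-])/C=C(\CC1OCCO1)C(OCC)OCC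
F2 | step 18 | C11 epimer of 33 | C[C@]12CCCC(C)(C)[C@@H]1C[C@H](O[Si](C)(C)C(C)(C)C)C(=C)[C@@H]2[C@H](O)/C=C(\CC1OCCO1)C(OCC)OCC
F3 | step 18 | methanesulfonate of F2 | C[C@]12CCCC(C)(C)[C@@H]1C[C@H](O[Si](C)(C)C(C)(C)C)C(=C)[C@@H]2[C@H](OS(C)(=O)=O)/C=C(\CC1OCCO1)C(OCC)OCC
F4 | step 3 | trans-4-allyl-4-methyl-3-(2-methyl-1-oxopropan-2-yl)-5-oxocyclohexyl acetate | C=CC[C@]1(C)C(=O)C[C@H](OC(C)=O)C[C@H]1C(C)(C)C=O
F5 | step 3 | trans-4-allyl-4-methyl-3-(2-methylbut-3-en-2-yl)-5-oxocyclohexyl acetate | C=CC[C@]1(C)C(=O)C[C@H](OC(C)=O)C[C@H]1C(C)(C)C=C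
F6 | step 9 | C7 triethylsilyl enol ether (Δ7, 9α-H) | C[C@]12CCCC(C)(C)[C@@H]1CC(O[Si](CC)(CC)CC)=C[C@@H]2COCc1ccc(OC)cc1
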